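**Retrosynthetic overview**
- The target is a cyclohept-2-en-1-one (ring C1–C7). Its C1 ketone, C2 hydroxymethyl and C2=C3 alkene are read as the 1,3-allylic transposition product of a Morita–Baylis–Hillman adduct.
- The only ring is therefore closed by forming C2–C3: the α-carbon of a vinyl ketone (C1, C2, future hydroxymethyl CH2) adds to the C3 aldehyde of an acyclic chain that already carries C5 (quaternary: Me, allyl) and C6 ((E)-silylvinyl).
- That chain comes from a δ-lactone: Rh-catalysed asymmetric conjugate addition of a β-silylvinyl boronate sets C6, methylation then anti-selective allylation sets C5, and lactol methoxymethylenation supplies C3.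
- After ring closure: acetate SN2′ transposition, C7 acetonylation anti to C6, cross-metathesis for the C5 side chain, Si → I → enol ester exchange, desilylation.

Key step: step 11

Remark: (S)-BINAP is assumed to give (S)-5 by the usual facial model for cyclic acceptors; if the sense is opposite, (R)-BINAP is used with no other change.

**Route**

Step 1
Reactants: 1 ethynyldimethylphenylsilane; 2 pinacolborane
Product: 3 (E)-2-[2-(dimethylphenylsilyl)ethenyl]-4,4,5,5-tetramethyl-1,3,2-dioxaborolane
Conditions: Cp2Zr(H)Cl (5 mol %), Et3N (10 mol %), neat, 60 °C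
Reagents that add atoms: none
Why: Zirconocene-hydride-catalysed alkyne hydroboration is a syn addition that puts boron on the unhindered terminal carbon, so the (E)-1-boryl-2-silylethene should result.

Step 2
Reactants: 3 (E)-silylvinyl boronate; 4 5,6-dihydro-2H-pyran-2-one
Product: 5 (S)-4-[(E)-2-(dimethylphenylsilyl)ethenyl]oxan-2-one
Conditions: [RhCl(C2H4)2]2 (2.5 mol %), (S)-BINAP (5.5 mol %), aq KOH (0.5 equiv), dioxane–H2O 10:1, 50 °C; 1 M HCl work-up
Reagents that add atoms: none
Why: Hayashi–Miyaura rhodium-catalysed asymmetric 1,4-addition of an alkenylboron reagent to a cyclic enoate, in which the (S)-BINAP–Rh alkenyl adds to one enantioface of the s-trans lactone and should set the future C6 as the S-lactone centre, while the acidic work-up recloses any saponified lactone.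

Step 3
Reactants: 5 (S)-silylvinyl lactone
Product: 6 (3R,4S)-4-[(E)-2-(dimethylphenylsilyl)ethenyl]-3-methyloxan-2-one (trans epimer drawn)
Conditions: LDA, THF, −78 °C; MeI, −78 → −40 °C
Reagents that add atoms: iodomethane, CI
Why: SN2 alkylation of the lactone lithium enolate should give mainly the trans product, and the new C3 centre is of no consequence because it is re-enolised in step 4.

Step 4
Reactants: 6 α-methyl lactone
Product: 7 (3R,4R)-3-allyl-4-[(E)-2-(dimethylphenylsilyl)ethenyl]-3-methyloxan-2-one
Conditions: LDA, THF–DMPU, −78 °C; allyl bromide, −78 → −30 °C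
Reagents that add atoms: allyl bromide, C=CCBr
Why: Enolate alkylation in which the planar α-methyl enolate is attacked anti to the adjacent silylvinyl group (held pseudoaxial by A(1,2) strain), so allyl should enter trans and methyl end up cis to it, which is the C5/C6 relationship of the target.

Step 5
Reactants: 7 quaternary lactone
Product: 8 (3R,4R)-3-allyl-4-[(E)-2-(dimethylphenylsilyl)ethenyl]-3-methyloxan-2-ol (anomers)
Conditions: DIBAL-H, CH2Cl2, −78 °C; Rochelle salt
Reagents that add atoms: none
Why: Partial hydride reduction of a lactone, whose tetrahedral aluminium hemiacetal is stable at −78 °C, should stop cleanly at the lactol, all the more so next to a quaternary carbon.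

Step 6
Reactants: 8 lactol
Product: 9 (3R,4R)-4-allyl-3-[(E)-2-(dimethylphenylsilyl)ethenyl]-6-methoxy-4-methylhex-5-en-1-ol (enol ether E/Z mixture)
Conditions: Ph3P(CH2OMe)Cl (4 equiv), KOtBu (3.8 equiv), THF, 0 → 45 °C
Reagents that add atoms: (methoxymethyl)triphenylphosphonium chloride, COC[P+](c1ccccc1)(c1ccccc1)c1ccccc1.[Cl-]
Why: Wittig methoxymethylenation of the open hydroxy-aldehyde form of the lactol (excess ylide deprotonates the lactol and drives ring opening) adds the C3 carbon as a masked aldehyde and frees the primary alcohol that becomes C1.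

Step 7
Reactants: 9 hydroxy enol ether
Product: 10 (3R,4R)-4-allyl-3-[(E)-2-(dimethylphenylsilyl)ethenyl]-6-methoxy-4-methylhex-5-enal
Conditions: Dess–Martin periodinane, pyridine, CH2Cl2, 0 °C → rt
Reagents that add atoms: none
Why: Dess–Martin oxidation of a primary alcohol under pyridine buffering should leave the acid-labile enol ether and the vinylsilane untouched.

Step 8
Reactants: 10 aldehyde
Product: 11 (5R,6R)-6-allyl-5-[(E)-2-(dimethylphenylsilyl)ethenyl]-8-methoxy-6-methylocta-1,7-dien-3-ol (C3 epimers)
Conditions: CH2=CHMgBr, THF, −78 °C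
Reagents that add atoms: vinylmagnesium bromide, C=C[Mg]Br
Why: Grignard 1,2-addition to the aldehyde should be clean, and the uncontrolled carbinol centre is removed by oxidation in step 9.

Step 9
Reactants: 11 allylic alcohol
Product: 12 (5R,6R)-6-allyl-5-[(E)-2-(dimethylphenylsilyl)ethenyl]-8-methoxy-6-methylocta-1,7-dien-3-one
Conditions: Dess–Martin periodinane, pyridine, CH2Cl2, 0 °C
Reagents that add atoms: none
Why: Dess–Martin oxidation of a secondary allylic alcohol gives the vinyl ketone under neutral, non-nucleophilic conditions that the enone and the enol ether tolerate.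

Step 10
Reactants: 12 vinyl ketone enol ether
Product: 13 (3S,4R)-3-allyl-4-[(E)-2-(dimethylphenylsilyl)ethenyl]-3-methyl-6-oxooct-7-enal
Conditions: TsOH·H2O (0.2 equiv), acetone–H2O 10:1, rt; used at once
Reagents that add atoms: water, O
Why: Acid-catalysed enol ether hydrolysis (C-protonation, hydration, loss of methanol) unveils the C3 aldehyde with a non-nucleophilic acid that should spare the vinyl ketone and the vinylsilane.

Step 11
Reactants: 13 vinyl ketone aldehyde
Product: 14 (5S,6R)-5-allyl-6-[(E)-2-(dimethylphenylsilyl)ethenyl]-3-hydroxy-5-methyl-2-methylidenecycloheptan-1-one (C3 epimers; 3S drawn)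
Conditions: PMe3 (0.3 equiv), t-AmOH, 0.01 M, rt
Reagents that add atoms: none
Why: PMe3 adds 1,4 to the vinyl ketone to give a β-phosphonium enolate whose α-carbon (C2) attacks the tethered aldehyde carbon (C3); alcohol-assisted proton transfer and E1cB loss of the phosphine then return the enone as its exocyclic methylene isomer. The closest known reaction type is the phosphine-catalysed intramolecular Morita–Baylis–Hillman cyclisation of enone–aldehydes, well established for five- and six-membered rings and known, though rare, for seven. The seven-membered carbocycle closes in a 7-(enolendo)-exo-trig aldol mode, helped by the quaternary C5 and the branched C6 in the tether (Thorpe–Ingold effect). The new C3 carbinol centre is under weak substrate control only and is left unassigned, because step 12 removes it. The step needs intramolecular aldol capture to win over intermolecular Rauhut–Currier dimerisation of the vinyl ketone and over aldehyde enolisation; high dilution, the non-basic phosphine and the pre-organised tether should secure this.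

Step 12
Reactants: 14 Baylis–Hillman alcohol
Product: 16 (5S,6R)-2-(acetoxymethyl)-5-allyl-6-[(E)-2-(dimethylphenylsilyl)ethenyl]-5-methylcyclohept-2-en-1-one, via secondary acetate 15 (not isolated)
Conditions: Ac2O, DMAP (cat.), pyridine, CH2Cl2, 0 °C → rt; then DABCO (0.3 equiv), THF, 55 °C
Reagents that add atoms: acetic anhydride, CC(=O)OC(C)=O
Why: O-acetylation followed by amine-catalysed SN2′ displacement and acetate return (allylic transposition of a Baylis–Hillman acetate) should funnel both C3 epimers to the thermodynamically preferred primary acetate with the endocyclic, conjugated C2=C3 alkene, which erases the C3 stereocentre.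

Step 13
Reactants: 16 primary allylic acetate
Product: 17 (5S,6R)-5-allyl-6-[(E)-2-(dimethylphenylsilyl)ethenyl]-2-(hydroxymethyl)-5-methylcyclohept-2-en-1-one
Conditions: K2CO3 (0.2 equiv), MeOH, 0 °C
Reagents that add atoms: none
Why: Base-catalysed transesterification of a primary acetate is fast at 0 °C, and brief exposure should avoid conjugate addition of methoxide to the hindered enone.

Step 14
Reactants: 17 primary allylic alcohol
Product: 18 (5S,6R)-5-allyl-2-[(tert-butyldimethylsilyloxy)methyl]-6-[(E)-2-(dimethylphenylsilyl)ethenyl]-5-methylcyclohept-2-en-1-one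
Conditions: TBSCl, imidazole, DMF, 0 °C → rt
Reagents that add atoms: tert-butyldimethylsilyl chloride, CC(C)(C)[Si](C)(C)Cl
Why: Silylation of the primary alcohol gives an ether that withstands LDA, mild acid, metathesis and copper, and can be removed at the end without harming an enol ester.

Step 15
Reactants: 19 2-methoxypropene
Product: 20 2-methoxyallyl bromide (3-bromo-2-methoxyprop-1-ene)
Conditions: NBS, CCl4, 0 °C → rt; distilled, used at once
Reagents that add atoms: N-bromosuccinimide, O=C1CCC(=O)N1Br
Why: Electrophilic bromination of the enol ether gives a bromo-oxocarbenium ion that loses an allylic proton to succinimide anion, the established preparation of this acetonyl cation equivalent (isomeric vinylic bromides are inert in step 16).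

Step 16
Reactants: 18 silyl-protected enone; 20 2-methoxyallyl bromide
Product: 22 (5S,6R,7S)-5-allyl-2-[(tert-butyldimethylsilyloxy)methyl]-6-[(E)-2-(dimethylphenylsilyl)ethenyl]-5-methyl-7-(2-oxopropyl)cyclohept-2-en-1-one, via 2-methoxyallyl ketone 21 (not isolated)
Conditions: LDA, THF, −78 °C; 20, DMPU, −78 → −30 °C; then 5% aq oxalic acid, THF, rt
Reagents that add atoms: water, O
Why: Kinetic α′-deprotonation by LDA gives the cross-conjugated C7 enolate, which is alkylated (SN2) by the allylic bromide anti to the neighbouring C6 silylvinyl group and so should set C7 as S (trans to C6), after which mild acid hydrolyses the enol ether to the methyl ketone without cleaving the TBS ether.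

Step 17
Reactants: 22 allyl diketone; 23 2-methylbut-3-en-2-ol
Product: 24 (5S,6R,7S)-2-[(tert-butyldimethylsilyloxy)methyl]-6-[(E)-2-(dimethylphenylsilyl)ethenyl]-5-[(E)-4-hydroxy-4-methylpent-2-en-1-yl]-5-methyl-7-(2-oxopropyl)cyclohept-2-en-1-one
Conditions: Hoveyda–Grubbs II (5 mol %), 23 (10 equiv), CH2Cl2, 40 °C
Reagents that add atoms: none
Why: Olefin cross-metathesis between the unhindered allyl terminus and a tertiary allylic alcohol that does not homodimerise should be E-selective, while the trisubstituted enone and the bulky 1,2-disubstituted vinylsilane are reluctant metathesis partners and should remain spectators.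

Step 18
Reactants: 24 vinylsilane
Product: 25 (5S,6R,7S)-2-[(tert-butyldimethylsilyloxy)methyl]-5-[(E)-4-hydroxy-4-methylpent-2-en-1-yl]-6-[(E)-2-iodoethenyl]-5-methyl-7-(2-oxopropyl)cyclohept-2-en-1-one
Conditions: NIS, 2,6-lutidine, (CF3)2CHOH, 0 °C
Reagents that add atoms: N-iodosuccinimide, O=C1CCC(=O)N1I
Why: Iododesilylation by ipso attack of iodonium on the vinylsilane (β-silyl cation, then loss of silicon) proceeds with retention of the E geometry in hexafluoroisopropanol, and the vinylsilane should be more nucleophilic than the electron-poor enone and the hindered allylic-alcohol alkene.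

Step 19
Reactants: 25 (E)-vinyl iodide; 26 3-methylbut-2-enoic acid
Product: 27 primary TBS ether of the target
Conditions: CuI (20 mol %), 3,4,7,8-tetramethyl-1,10-phenanthroline (40 mol %), 26 (2.2 equiv), Cs2CO3 (1.0 equiv), toluene, 70 °C, dark
Reagents that add atoms: none
Why: Ullmann-type copper(I)-mediated C–O coupling of an alkenyl iodide with a carboxylate (oxidative addition, then reductive elimination at copper) retains the E geometry, and the excess acid leaves only carboxylate as base, which should protect the 1,4-diketone and the C7 centre.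

Step 20
Reactants: 27 silyl-protected enol ester
Product: 28 target CNP0351090.2
Conditions: HF·pyridine, pyridine, THF, 0 °C → rt
Reagents that add atoms: none
Why: Buffered fluoride cleavage of the primary TBS ether should leave the enol ester, the tertiary allylic alcohol and the epimerisable C7 centre intact.

**Compound list**
1 | ethynyldimethylphenylsilane | C#C[Si](C)(C)c1ccccc1 | starting material
2 | pinacolborane | [H]B1OC(C)(C)C(C)(C)O1 | starting material
3 | (E)-2-[2-(dimethylphenylsilyl)ethenyl]-4,4,5,5-tetramethyl-1,3,2-dioxaborolane | C[Si](C)(/C=C/B1OC(C)(C)C(C)(C)O1)c1ccccc1 | intermediate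
4 | 5,6-dihydro-2H-pyran-2-one | O=C1C=CCCO1 | starting material
5 | (S)-4-[(E)-2-(dimethylphenylsilyl)ethenyl]oxan-2-one | O=C1C[C@@H](/C=C/[Si](C)(C)c2ccccc2)CCO1 | intermediate
6 | (3R,4S)-4-[(E)-2-(dimethylphenylsilyl)ethenyl]-3-methyloxan-2-one (trans epimer drawn) | O=C1[C@H](C)[C@@H](/C=C/[Si](C)(C)c2ccccc2)CCO1 | intermediate
7 | (3R,4R)-3-allyl-4-[(E)-2-(dimethylphenylsilyl)ethenyl]-3-methyloxan-2-one | O=C1[C@](C)(CC=C)[C@@H](/C=C/[Si](C)(C)c2ccccc2)CCO1 | intermediate
8 | (3R,4R)-3-allyl-4-[(E)-2-(dimethylphenylsilyl)ethenyl]-3-methyloxan-2-ol (anomers) | OC1[C@](C)(CC=C)[C@@H](/C=C/[Si](C)(C)c2ccccc2)CCO1 | intermediate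
9 | (3R,4R)-4-allyl-3-[(E)-2-(dimethylphenylsilyl)ethenyl]-6-methoxy-4-methylhex-5-en-1-ol (enol ether E/Z) | OCC[C@H](/C=C/[Si](C)(C)c1ccccc1)[C@@](C)(CC=C)C=COC | intermediate
10 | (3R,4R)-4-allyl-3-[(E)-2-(dimethylphenylsilyl)ethenyl]-6-methoxy-4-methylhex-5-enal | O=CC[C@H](/C=C/[Si](C)(C)c1ccccc1)[C@@](C)(CC=C)C=COC | intermediate
11 | (5R,6R)-6-allyl-5-[(E)-2-(dimethylphenylsilyl)ethenyl]-8-methoxy-6-methylocta-1,7-dien-3-ol (C3 epimers) | C=CC(O)C[C@H](/C=C/[Si](C)(C)c1ccccc1)[C@@](C)(CC=C)C=COC | intermediate
12 | (5R,6R)-6-allyl-5-[(E)-2-(dimethylphenylsilyl)ethenyl]-8-methoxy-6-methylocta-1,7-dien-3-one | C=CC(=O)C[C@H](/C=C/[Si](C)(C)c1ccccc1)[C@@](C)(CC=C)C=COC | intermediate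
13 | (3S,4R)-3-allyl-4-[(E)-2-(dimethylphenylsilyl)ethenyl]-3-methyl-6-oxooct-7-enal (key-step precursor) | C=CC(=O)C[C@H](/C=C/[Si](C)(C)c1ccccc1)[C@@](C)(CC=C)CC=O | intermediate
14 | (5S,6R)-5-allyl-6-[(E)-2-(dimethylphenylsilyl)ethenyl]-3-hydroxy-5-methyl-2-methylidenecycloheptan-1-one (C3 epimers; 3S drawn) | C=C1C(=O)C[C@H](/C=C/[Si](C)(C)c2ccccc2)[C@@](C)(CC=C)C[C@@H]1O | intermediate
15 | C3 acetate of 14 (3S drawn) | C=C1C(=O)C[C@H](/C=C/[Si](C)(C)c2ccccc2)[C@@](C)(CC=C)C[C@@H]1OC(C)=O | intermediate
16 | (5S,6R)-2-(acetoxymethyl)-5-allyl-6-[(E)-2-(dimethylphenylsilyl)ethenyl]-5-methylcyclohept-2-en-1-one | CC(=O)OCC1=CC[C@](C)(CC=C)[C@@H](/C=C/[Si](C)(C)c2ccccc2)CC1=O | intermediate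
17 | (5S,6R)-5-allyl-6-[(E)-2-(dimethylphenylsilyl)ethenyl]-2-(hydroxymethyl)-5-methylcyclohept-2-en-1-one | OCC1=CC[C@](C)(CC=C)[C@@H](/C=C/[Si](C)(C)c2ccccc2)CC1=O | intermediate
18 | (5S,6R)-5-allyl-2-[(tert-butyldimethylsilyloxy)methyl]-6-[(E)-2-(dimethylphenylsilyl)ethenyl]-5-methylcyclohept-2-en-1-one | CC(C)(C)[Si](C)(C)OCC1=CC[C@](C)(CC=C)[C@@H](/C=C/[Si](C)(C)c2ccccc2)CC1=O | intermediate
19 | 2-methoxypropene | COC(C)=C | starting material
20 | 2-methoxyallyl bromide | COC(=C)CBr | intermediate
21 | (5S,6R,7S)-5-allyl-2-[(tert-butyldimethylsilyloxy)methyl]-6-[(E)-2-(dimethylphenylsilyl)ethenyl]-7-(2-methoxyprop-2-en-1-yl)-5-methylcyclohept-2-en-1-one | COC(=C)C[C@@H]1C(=O)C(CO[Si](C)(C)C(C)(C)C)=CC[C@](C)(CC=C)[C@H]1/C=C/[Si](C)(C)c1ccccc1 | intermediate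
22 | (5S,6R,7S)-5-allyl-2-[(tert-butyldimethylsilyloxy)methyl]-6-[(E)-2-(dimethylphenylsilyl)ethenyl]-5-methyl-7-(2-oxopropyl)cyclohept-2-en-1-one | CC(=O)C[C@@H]1C(=O)C(CO[Si](C)(C)C(C)(C)C)=CC[C@](C)(CC=C)[C@H]1/C=C/[Si](C)(C)c1ccccc1 | intermediate
23 | 2-methylbut-3-en-2-ol | CC(C)(O)C=C | starting material
24 | (5S,6R,7S)-2-[(tert-butyldimethylsilyloxy)methyl]-6-[(E)-2-(dimethylphenylsilyl)ethenyl]-5-[(E)-4-hydroxy-4-methylpent-2-en-1-yl]-5-methyl-7-(2-oxopropyl)cyclohept-2-en-1-one | CC(=O)C[C@@H]1C(=O)C(CO[Si](C)(C)C(C)(C)C)=CC[C@](C)(C/C=C/C(C)(C)O)[C@H]1/C=C/[Si](C)(C)c1ccccc1 | intermediate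
25 | (5S,6R,7S)-2-[(tert-butyldimethylsilyloxy)methyl]-5-[(E)-4-hydroxy-4-methylpent-2-en-1-yl]-6-[(E)-2-iodoethenyl]-5-methyl-7-(2-oxopropyl)cyclohept-2-en-1-one | CC(=O)C[C@@H]1C(=O)C(CO[Si](C)(C)C(C)(C)C)=CC[C@](C)(C/C=C/C(C)(C)O)[C@H]1/C=C/I | intermediate
26 | 3-methylbut-2-enoic acid (senecioic acid) | CC(C)=CC(=O)O | starting material
27 | primary TBS ether of the target (5S,6S,7S) | CC(=O)C[C@@H]1C(=O)C(CO[Si](C)(C)C(C)(C)C)=CC[C@](C)(C/C=C/C(C)(C)O)[C@H]1/C=C/OC(=O)C=C(C)C | intermediate
28 | CNP0351090.2: (E)-enol 3-methylbut-2-enoate at C6 of (5S,6S,7S)-2-(hydroxymethyl)-5-[(E)-4-hydroxy-4-methylpent-2-en-1-yl]-5-methyl-7-(2-oxopropyl)cyclohept-2-en-1-one | CC(=O)C[C@@H]1C(=O)C(CO)=CC[C@](C)(C/C=C/C(C)(C)O)[C@H]1/C=C/OC(=O)C=C(C)C | target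

**Step count and risks**
Total steps: 20. Longest linear sequence: 19 (steps 1–14 and 16–20; step 15 is a one-step side branch).

Step 11 (ring closure). The slow seven-membered aldol capture may lose to intermolecular Rauhut–Currier oligomerisation of the vinyl ketone, or the reaction may stall before phosphine release. The fallback sets out from 13 and returns at 14, making the same C2–C3 bond by a stoichiometric Michael–aldol–elimination sequence. Me2AlSPh (from AlMe3 and PhSH, CH2Cl2, −78 °C) adds thiolate to the vinyl ketone, and the aluminium enolate closes onto the aldehyde to give the β-hydroxy sulfide (5S,6R)-5-allyl-6-[(E)-2-(dimethylphenylsilyl)ethenyl]-3-hydroxy-5-methyl-2-[(phenylsulfanyl)methyl]cycloheptan-1-one F1. NaIO4 (MeOH–H2O, 0 °C) oxidises it to the corresponding sulfoxide F2. Warming F2 in toluene (80 °C, CaCO3) brings about syn-elimination through the only β-hydrogen (C2–H) and gives 14.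

Step 19 (enol ester). C–O reductive elimination at copper may be slow, which would let reductive dimerisation or protodehalogenation of the vinyl iodide take over; prolonged heating may also cause aldol condensation of the 1,4-diketone or C7 epimerisation. The fallback sets out from 25 and returns at 27, replacing the Ullmann-type coupling by an oxidative (Chan–Lam-type) coupling at room temperature. Miyaura borylation of 25 (B2pin2, PdCl2(PPh3)2, PPh3, KOPh, toluene, 50 °C) gives the (E)-alkenyl pinacol boronate F3. KHF2 (MeOH–H2O) converts it into the potassium (E)-alkenyltrifluoroborate F4. F4 is then coupled with 26 (CuBr cat., DMAP, 4 Å MS, O2, CH2Cl2, rt) to give 27 with retention of the E geometry.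

Step 16 (C7 acetonylation). Proton exchange between product and enolate may lead to over-alkylation, the labile bromide may decompose before it is consumed, or the TBS ether may be lost during enol ether hydrolysis. If only the C7 epimer ratio is unsatisfactory, equilibration of 22 with DBU towards the trans isomer would be tried first. The fallback sets out from 18 and returns at 24, building the methyl ketone by allylation and Wacker oxidation once the side chain is in place. Cross-metathesis of 18 with 23 (Hoveyda–Grubbs II, CH2Cl2, 40 °C) gives the side-chain alcohol (5S,6R)-2-[(tert-butyldimethylsilyloxy)methyl]-6-[(E)-2-(dimethylphenylsilyl)ethenyl]-5-[(E)-4-hydroxy-4-methylpent-2-en-1-yl]-5-methylcyclohept-2-en-1-one F5. LDA (2.2 equiv, giving alkoxide and kinetic enolate) and allyl iodide at −78 °C then give the trans C7-allyl ketone F6, whose allyl group is the only terminal alkene in the molecule. Tsuji–Wacker oxidation (PdCl2, CuCl, O2, DMF–H2O) converts F6 into 24, and the route resumes at step 18.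

**Further compounds**
F1 | step 11 | (5S,6R)-5-allyl-6-[(E)-2-(dimethylphenylsilyl)ethenyl]-3-hydroxy-5-methyl-2-[(phenylsulfanyl)methyl]cycloheptan-1-one | O=C1C[C@H](/C=C/[Si](C)(C)c2ccccc2)[C@@](C)(CC=C)CC(O)C1CSc3ccccc3
F2 | step 11 | sulfoxide of F1 | O=C1C[C@H](/C=C/[Si](C)(C)c2ccccc2)[C@@](C)(CC=C)CC(O)C1CS(=O)c3ccccc3
F3 | step 19 | (E)-alkenyl pinacol boronate corresponding to 25 | CC(=O)C[C@@H]1C(=O)C(CO[Si](C)(C)C(C)(C)C)=CC[C@](C)(C/C=C/C(C)(C)O)[C@H]1/C=C/B2OC(C)(C)C(C)(C)O2
F4 | step 19 | potassium (E)-alkenyltrifluoroborate corresponding to 25 | CC(=O)C[C@@H]1C(=O)C(CO[Si](C)(C)C(C)(C)C)=CC[C@](C)(C/C=C/C(C)(C)O)[C@H]1/C=C/[B-](F)(F)F.[K+]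
F5 | step 16 | (5S,6R)-2-[(tert-butyldimethylsilyloxy)methyl]-6-[(E)-2-(dimethylphenylsilyl)ethenyl]-5-[(E)-4-hydroxy-4-methylpent-2-en-1-yl]-5-methylcyclohept-2-en-1-one | CC(C)(C)[Si](C)(C)OCC1=CC[C@](C)(C/C=C/C(C)(C)O)[C@@H](/C=C/[Si](C)(C)c2ccccc2)CC1=O
F6 | step 16 | (5S,6R,7S)-7-allyl-2-[(tert-butyldimethylsilyloxy)methyl]-6-[(E)-2-(dimethylphenylsilyl)ethenyl]-5-[(E)-4-hydroxy-4-methylpent-2-en-1-yl]-5-methylcyclohept-2-en-1-one | C=CC[C@@H]1C(=O)C(CO[Si](C)(C)C(C)(C)C)=CC[C@](C)(C/C=C/C(C)(C)O)[C@H]1/C=C/[Si](C)(C)c1ccccc1
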